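**Retrosynthetic overview**

1. Numbering follows the target as an octahydronaphthalene: C-1 carries CH3/CO2Me, C-3 is the ketone, C-4=C-4a is the alkene, C-5 is quaternary, C-6 is CH–CH3, C-8a is the ring-fusion CH. Ring A is C-1 to C-4a plus C-8a; ring B is C-4a to C-8a.
2. Target ⇐ silyl ether 21 ⇐ aldehyde 20; the 6-methyl group is carried as CH2CHO and cut back by rhodium decarbonylation.
3. 20 ⇐ dienone 13 + side-chain organomagnesium 17. A 1,6-addition gives a silyl dienol ether of fixed geometry, and its γ-carbon C-5 then closes ring B onto C-6. The enabling feature is that C-5 is the exocyclic γ-carbon of the ring A enone (C-3=O, C-4=C-4a), a vinylogous enolate position.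
4. 13 ⇐ Diels–Alder adduct 5 (siloxydiene 4 + formyl acrylate 2; sets C-1 and C-8a) by methylenation, B-alkyl Suzuki–Miyaura coupling and two Saegusa–Ito oxidations.
5. Ring A is formed first (Diels–Alder), ring B last (key step); the side chain comes from (S)-2-methylbutane-1,4-diol.

Key step: step 11

**Step 1**
Reactants: 1 methyl (2E)-2-methylbut-2-enoate
Product: 2 methyl (2E)-2-methyl-4-oxobut-2-enoate
Conditions: SeO2, 1,4-dioxane, 100 °C
Reagents that add atoms: selenium dioxide, O=[Se]=O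
Why: Riley oxidation: in an α,β-unsaturated ester the ene/[2,3]-sigmatropic sequence takes hydrogen from the γ-methyl group, which is carried on to the aldehyde with the (E)-geometry (ester trans to formyl) kept; no stereocentre is formed.

**Step 2**
Reactants: 3 but-3-en-2-one
Product: 4 2-[(tert-butyldimethylsilyl)oxy]buta-1,3-diene
Conditions: t-BuMe2SiOTf, Et3N, Et2O, 0 °C
Reagents that add atoms: tert-butyldimethylsilyl trifluoromethanesulfonate, CC(C)(C)[Si](C)(C)OS(=O)(=O)C(F)(F)F
Why: Soft enolisation and O-silylation of a methyl ketone with one enolisable position should give the 2-siloxydiene; no stereocentre is formed.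

**Step 3**
Reactants: 2 methyl (2E)-2-methyl-4-oxobut-2-enoate; 4 2-[(tert-butyldimethylsilyl)oxy]buta-1,3-diene
Product: 5 methyl (1S,6S)-3-[(tert-butyldimethylsilyl)oxy]-6-formyl-1-methylcyclohex-3-ene-1-carboxylate
Conditions: 1-(2-methylphenyl)-3,3-diphenyltetrahydro-1H,3H-pyrrolo[1,2-c][1,3,2]oxazaborole (20 mol%, enantiomer chosen for the configuration of 5), Tf2NH (18 mol%), CH2Cl2, −78 °C
Reagents that add atoms: none
Why: Diels–Alder reaction under cationic oxazaborolidine catalysis: the boron acid binds the formyl oxygen, so the nucleophilic CH2 terminus next to the siloxy carbon bonds to the carbon β to the formyl group (the methyl/ester-bearing carbon, future C-1); suprafacial addition to the (E)-alkene fixes CO2Me trans to CHO (C-1/C-8a relative configuration), and the catalyst must direct the diene to the Si face of the formyl-bearing carbon to set both centres absolutely (whichever catalyst antipode does so is the one used).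

**Step 4**
Reactants: 5 methyl (1S,6S)-3-[(tert-butyldimethylsilyl)oxy]-6-formyl-1-methylcyclohex-3-ene-1-carboxylate
Product: 6 methyl (1S,6R)-3-[(tert-butyldimethylsilyl)oxy]-6-ethenyl-1-methylcyclohex-3-ene-1-carboxylate
Conditions: Ph3PCH3Br, KN(SiMe3)2, THF, −78 to 0 °C
Reagents that add atoms: methyltriphenylphosphonium bromide, C[P+](c1ccccc1)(c1ccccc1)c1ccccc1.[Br-]
Why: Wittig methylenation of the aldehyde only (the hindered ester and the silyl enol ether are inert); the low temperature should keep the α-stereocentre from epimerising, and the descriptor changes to R by priority alone.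

**Step 5**
Reactants: 7 3,3-diethoxyprop-1-yne
Product: 8 (1E)-3,3-diethoxy-1-iodoprop-1-ene
Conditions: Cp2Zr(H)Cl, CH2Cl2, 25 °C; then I2, 0 °C
Reagents that add atoms: iodine, II
Why: Hydrozirconation adds Zr–H syn with zirconium on the terminal carbon, and iodinolysis with retention should give the (E)-iodoalkene.

**Step 6**
Reactants: 6 methyl (1S,6R)-3-[(tert-butyldimethylsilyl)oxy]-6-ethenyl-1-methylcyclohex-3-ene-1-carboxylate; 8 (1E)-3,3-diethoxy-1-iodoprop-1-ene
Product: 10 methyl (1S,6S)-3-[(tert-butyldimethylsilyl)oxy]-6-[(3E)-5,5-diethoxypent-3-en-1-yl]-1-methylcyclohex-3-ene-1-carboxylate, via alkylborane 9 (not isolated)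
Conditions: 9-BBN, THF, 25 °C; then 8, PdCl2(dppf) (5 mol%), AsPh3, Cs2CO3, DMF–H2O, 25 °C
Reagents that add atoms: none
Why: Anti-Markovnikov hydroboration of the only monosubstituted alkene (the siloxy-bearing ring alkene is trisubstituted and slow), then B-alkyl Suzuki–Miyaura coupling with retention of the (E)-iodoalkene geometry; no stereocentre is touched.

**Step 7**
Reactants: 10 methyl (1S,6S)-3-[(tert-butyldimethylsilyl)oxy]-6-[(3E)-5,5-diethoxypent-3-en-1-yl]-1-methylcyclohex-3-ene-1-carboxylate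
Product: 11 methyl (1S,2S)-2-[(3E)-5,5-diethoxypent-3-en-1-yl]-1-methyl-5-oxocyclohex-3-ene-1-carboxylate
Conditions: Pd(OAc)2, MeCN, 40 °C
Reagents that add atoms: none
Why: Saegusa–Ito oxidation: divalent palladium forms the C-4-bound enolate from the regiodefined silyl enol ether and β-hydride elimination can only take hydrogen from C-4a, giving the C-3 ketone with the C-4=C-4a alkene; C-8a is untouched.

**Step 8**
Reactants: 11 methyl (1S,2S)-2-[(3E)-5,5-diethoxypent-3-en-1-yl]-1-methyl-5-oxocyclohex-3-ene-1-carboxylate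
Product: 13 methyl (1S,2S)-2-[(3E)-5,5-diethoxypent-3-en-1-yl]-1-methyl-5-oxo-3-(prop-1-en-2-yl)cyclohex-3-ene-1-carboxylate, via trimethylsilyl enol ether 12 (not isolated)
Conditions: CH2=C(CH3)MgBr, CuBr·SMe2 (10 mol%), Me3SiCl, THF, −78 °C; then Pd(OAc)2, MeCN, 25 °C
Reagents that add atoms: prop-1-en-2-ylmagnesium bromide, CC(=C)[Mg]Br
Why: Copper-catalysed conjugate addition of the alkenylmagnesium reagent to C-4a with in situ silylation, then Saegusa–Ito oxidation of the resulting silyl enol ether, should restore the C-4=C-4a alkene now bearing the 2-propenyl group; the transient C-4a stereocentre is destroyed and C-8a is untouched.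

**Step 9**
Reactants: 14 (2S)-2-methylbutane-1,4-diol
Product: 15 (2S)-4-[(tert-butyldiphenylsilyl)oxy]-2-methylbutan-1-ol
Conditions: t-BuPh2SiCl (1.0 equiv), imidazole, CH2Cl2, −20 °C
Reagents that add atoms: tert-butyl(chloro)diphenylsilane, CC(C)(C)[Si](Cl)(c1ccccc1)c1ccccc1
Why: Silylation under steric control: the bulky chlorosilane should take the hydroxyl on the unbranched CH2CH2 end in preference to the β-branched CH2OH, the regioisomer being removed by chromatography; the stereocentre is untouched.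

**Step 10**
Reactants: 15 (2S)-4-[(tert-butyldiphenylsilyl)oxy]-2-methylbutan-1-ol
Product: 16 [(3S)-4-bromo-3-methylbutoxy](tert-butyl)diphenylsilane
Conditions: CBr4, PPh3, CH2Cl2, 0 °C
Reagents that add atoms: tetrabromomethane, BrC(Br)(Br)Br
Why: Appel reaction: SN2 displacement at the primary carbon, with the adjacent stereocentre not involved.

**Step 11**
Reactants: 13 methyl (1S,2S)-2-[(3E)-5,5-diethoxypent-3-en-1-yl]-1-methyl-5-oxo-3-(prop-1-en-2-yl)cyclohex-3-ene-1-carboxylate; 16 [(3S)-4-bromo-3-methylbutoxy](tert-butyl)diphenylsilane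
Product: 20 methyl (1S,5S,6S,8aS)-5-{(3R)-5-[(tert-butyldiphenylsilyl)oxy]-3-methylpentyl}-1,5-dimethyl-3-oxo-6-(2-oxoethyl)-1,2,3,5,6,7,8,8a-octahydronaphthalene-1-carboxylate, via organomagnesium reagent 17 (not isolated), via trimethylsilyl dienol ether 18 (not isolated), via ethyl enol ether 19 (not isolated)
Conditions: 16, Mg, THF, 25 °C; then 13, CuBr·SMe2 (10 mol%), Me3SiCl, THF, −78 °C; Et3N, pentane, filtration; then Me3SiOTf (20 mol%), CH2Cl2, −78 °C; 1 M HCl, THF, 0 °C
Reagents that add atoms: water, O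
Why: Organomagnesium reagent 17 adds under copper catalysis to the terminal CH2 of the 2-propenyl group of 13 (1,6-addition to a 3-alkenylcyclohexenone) and Me3SiCl traps the extended enolate as silyl dienol ether 18; addition through the s-trans diene conformer should place the new chain on the C-8a side of the exocyclic C-4a=C-5 double bond ((E)-isomer), since the s-cis form presses the 5-methyl group against H-8a and the C-8 arm. Me3SiOTf then ionises the allylic acetal to a 1-ethoxyallyl cation, which C-5 (the γ-carbon of the 1-siloxydiene) attacks at C-6 in an intramolecular vinylogous Mukaiyama–Michael reaction (closest known type: Lewis-acid-mediated conjugate addition of silyl dienol ethers to enals and their acetals); silyl loss regenerates the C-3 ketone/C-4=C-4a enone and the acid work-up hydrolyses enol ether 19 to aldehyde 20. Ring B closes 6-exo-trig with respect to the acceptor alkene, with the donor double bond C-4a=C-5 inside the new ring, through a chair in which C-8 is pseudoaxial on ring A to relieve allylic 1,3-strain with the C-5 substituent. C-5 is set by the fixed geometry of the C-4a=C-5 double bond together with delivery of C-6 from the face that carries the tether, which puts the side chain cis to H-8a and the 5-methyl group trans. C-6 is set by a compact synclinal transition state in which the cationic ene unit lies over C-4a/C-4 of the electron-rich diene and not in the cleft between the two substituents of the fully substituted C-5, which puts the CH2CHO group (the later 6-methyl) cis to the 5-methyl group and trans to the side chain. The step needs γ-attack (C-5) over α-attack (C-4), secured by the larger terminal HOMO coefficient of the 1-siloxydiene and by the loss of enone conjugation in the bridged alternative; it also needs conjugate attack (six-membered ring) over attack at the acetal carbon (eight-membered ring), and 1,6- over 1,4-addition, secured by the fully substituted C-4a.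

**Step 12**
Reactants: 20 methyl (1S,5S,6S,8aS)-5-{(3R)-5-[(tert-butyldiphenylsilyl)oxy]-3-methylpentyl}-1,5-dimethyl-3-oxo-6-(2-oxoethyl)-1,2,3,5,6,7,8,8a-octahydronaphthalene-1-carboxylate
Product: 21 methyl (1S,5S,6R,8aS)-5-{(3R)-5-[(tert-butyldiphenylsilyl)oxy]-3-methylpentyl}-1,5,6-trimethyl-3-oxo-1,2,3,5,6,7,8,8a-octahydronaphthalene-1-carboxylate
Conditions: RhCl(PPh3)3 (1.1 equiv), toluene, 110 °C
Reagents that add atoms: none
Why: Tsuji–Wilkinson decarbonylation: monovalent rhodium inserts into the formyl C–H bond, extrudes CO and forms the C–H bond by reductive elimination, turning CH2CHO into CH3; C-6 is not involved, its descriptor changing to R by priority alone.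

**Step 13**
Reactants: 21 methyl (1S,5S,6R,8aS)-5-{(3R)-5-[(tert-butyldiphenylsilyl)oxy]-3-methylpentyl}-1,5,6-trimethyl-3-oxo-1,2,3,5,6,7,8,8a-octahydronaphthalene-1-carboxylate
Product: 22 methyl (1S,5S,6R,8aS)-5-[(3R)-5-hydroxy-3-methylpentyl]-1,5,6-trimethyl-3-oxo-1,2,3,5,6,7,8,8a-octahydronaphthalene-1-carboxylate
Conditions: Bu4NF, AcOH, THF, 25 °C
Reagents that add atoms: none
Why: Fluoride-mediated cleavage of the silyl ether; the acetic acid buffer should keep the enone γ-position (C-8a) and the ester from base-induced change.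

**Compound list**

1 | methyl (2E)-2-methylbut-2-enoate | COC(=O)/C(C)=C/C | starting material
2 | methyl (2E)-2-methyl-4-oxobut-2-enoate | COC(=O)/C(C)=C/C=O | intermediate
3 | but-3-en-2-one | CC(=O)C=C | starting material
4 | 2-[(tert-butyldimethylsilyl)oxy]buta-1,3-diene | C=CC(=C)O[Si](C)(C)C(C)(C)C | intermediate
5 | methyl (1S,6S)-3-[(tert-butyldimethylsilyl)oxy]-6-formyl-1-methylcyclohex-3-ene-1-carboxylate | COC(=O)[C@@]1(C)CC(O[Si](C)(C)C(C)(C)C)=CC[C@@H]1C=O | intermediate
6 | methyl (1S,6R)-3-[(tert-butyldimethylsilyl)oxy]-6-ethenyl-1-methylcyclohex-3-ene-1-carboxylate | COC(=O)[C@@]1(C)CC(O[Si](C)(C)C(C)(C)C)=CC[C@@H]1C=C | intermediate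
7 | 3,3-diethoxyprop-1-yne | C#CC(OCC)OCC | starting material
8 | (1E)-3,3-diethoxy-1-iodoprop-1-ene | CCOC(OCC)/C=C/I | intermediate
9 | methyl (1S,6S)-6-[2-(9-borabicyclo[3.3.1]nonan-9-yl)ethyl]-3-[(tert-butyldimethylsilyl)oxy]-1-methylcyclohex-3-ene-1-carboxylate | COC(=O)[C@@]1(C)CC(O[Si](C)(C)C(C)(C)C)=CC[C@@H]1CCB1C2CCCC1CCC2 | intermediate
10 | methyl (1S,6S)-3-[(tert-butyldimethylsilyl)oxy]-6-[(3E)-5,5-diethoxypent-3-en-1-yl]-1-methylcyclohex-3-ene-1-carboxylate | COC(=O)[C@@]1(C)CC(O[Si](C)(C)C(C)(C)C)=CC[C@@H]1CC/C=C/C(OCC)OCC | intermediate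
11 | methyl (1S,2S)-2-[(3E)-5,5-diethoxypent-3-en-1-yl]-1-methyl-5-oxocyclohex-3-ene-1-carboxylate | COC(=O)[C@@]1(C)CC(=O)C=C[C@@H]1CC/C=C/C(OCC)OCC | intermediate
12 | methyl (1S,2S)-2-[(3E)-5,5-diethoxypent-3-en-1-yl]-1-methyl-3-(prop-1-en-2-yl)-5-[(trimethylsilyl)oxy]cyclohex-4-ene-1-carboxylate (C-3 epimers) | COC(=O)[C@@]1(C)CC(O[Si](C)(C)C)=CC(C(C)=C)[C@@H]1CC/C=C/C(OCC)OCC | intermediate
13 | methyl (1S,2S)-2-[(3E)-5,5-diethoxypent-3-en-1-yl]-1-methyl-5-oxo-3-(prop-1-en-2-yl)cyclohex-3-ene-1-carboxylate | COC(=O)[C@@]1(C)CC(=O)C=C(C(C)=C)[C@@H]1CC/C=C/C(OCC)OCC | intermediate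
14 | (2S)-2-methylbutane-1,4-diol | OC[C@@H](C)CCO | starting material
15 | (2S)-4-[(tert-butyldiphenylsilyl)oxy]-2-methylbutan-1-ol | OC[C@@H](C)CCO[Si](c1ccccc1)(c1ccccc1)C(C)(C)C | intermediate
16 | [(3S)-4-bromo-3-methylbutoxy](tert-butyl)diphenylsilane | BrC[C@@H](C)CCO[Si](c1ccccc1)(c1ccccc1)C(C)(C)C | intermediate
17 | {(2S)-4-[(tert-butyldiphenylsilyl)oxy]-2-methylbutyl}magnesium bromide | Br[Mg]C[C@@H](C)CCO[Si](c1ccccc1)(c1ccccc1)C(C)(C)C | intermediate
18 | methyl (1S,2S,3E)-3-{(5R)-7-[(tert-butyldiphenylsilyl)oxy]-5-methylheptan-2-ylidene}-2-[(3E)-5,5-diethoxypent-3-en-1-yl]-1-methyl-5-[(trimethylsilyl)oxy]cyclohex-4-ene-1-carboxylate | COC(=O)[C@@]1(C)CC(O[Si](C)(C)C)=C/C(=C(\C)CC[C@@H](C)CCO[Si](c2ccccc2)(c2ccccc2)C(C)(C)C)[C@@H]1CC/C=C/C(OCC)OCC | intermediate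
19 | methyl (1S,5S,6S,8aS)-5-{(3R)-5-[(tert-butyldiphenylsilyl)oxy]-3-methylpentyl}-6-(3-ethoxyprop-2-en-1-yl)-1,5-dimethyl-3-oxo-1,2,3,5,6,7,8,8a-octahydronaphthalene-1-carboxylate (enol ether E/Z mixture) | COC(=O)[C@@]1(C)CC(=O)C=C2[C@@H]1CC[C@@H](CC=COCC)[C@]2(C)CC[C@@H](C)CCO[Si](c1ccccc1)(c1ccccc1)C(C)(C)C | intermediate
20 | methyl (1S,5S,6S,8aS)-5-{(3R)-5-[(tert-butyldiphenylsilyl)oxy]-3-methylpentyl}-1,5-dimethyl-3-oxo-6-(2-oxoethyl)-1,2,3,5,6,7,8,8a-octahydronaphthalene-1-carboxylate | COC(=O)[C@@]1(C)CC(=O)C=C2[C@@H]1CC[C@@H](CC=O)[C@]2(C)CC[C@@H](C)CCO[Si](c1ccccc1)(c1ccccc1)C(C)(C)C | intermediate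
21 | methyl (1S,5S,6R,8aS)-5-{(3R)-5-[(tert-butyldiphenylsilyl)oxy]-3-methylpentyl}-1,5,6-trimethyl-3-oxo-1,2,3,5,6,7,8,8a-octahydronaphthalene-1-carboxylate | COC(=O)[C@@]1(C)CC(=O)C=C2[C@@H]1CC[C@@H](C)[C@]2(C)CC[C@@H](C)CCO[Si](c1ccccc1)(c1ccccc1)C(C)(C)C | intermediate
22 | methyl (1S,5S,6R,8aS)-5-[(3R)-5-hydroxy-3-methylpentyl]-1,5,6-trimethyl-3-oxo-1,2,3,5,6,7,8,8a-octahydronaphthalene-1-carboxylate | COC(=O)[C@@]1(C)CC(=O)C=C2[C@@H]1CC[C@@H](C)[C@]2(C)CC[C@@H](C)CCO | target

**Step count**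

Total: 13 steps. Longest linear sequence: 9 steps (1, 3, 4, 6, 7, 8, 11, 12, 13).

**Steps most likely to fail**

Step 11 (key step). The ring closure may suffer from α-attack at C-4 in place of γ-attack at C-5, from 1,6-addition through the s-cis conformer (which inverts C-5), or from poor facial selectivity at C-6. The fallback sets out from 13 and returns at 20. The copper-catalysed 1,6-addition of 17 is run without Me3SiCl and the magnesium dienolate is silylated with t-BuMe2SiOTf to give the isolable methyl (1S,2S,3E)-5-[(tert-butyldimethylsilyl)oxy]-3-{(5R)-7-[(tert-butyldiphenylsilyl)oxy]-5-methylheptan-2-ylidene}-2-[(3E)-5,5-diethoxypent-3-en-1-yl]-1-methylcyclohex-4-ene-1-carboxylate F1. Brief treatment with oxalic acid on wet silica gel should free the enal, methyl (1S,2S,3E)-5-[(tert-butyldimethylsilyl)oxy]-3-{(5R)-7-[(tert-butyldiphenylsilyl)oxy]-5-methylheptan-2-ylidene}-1-methyl-2-[(3E)-5-oxopent-3-en-1-yl]cyclohex-4-ene-1-carboxylate F2, with the silyl dienol ether kept. Ring B is then closed by iminium-ion organocatalysis ((2R,5R)-5-benzyl-2-tert-butyl-3-methylimidazolidin-4-one trifluoroacetate, CH2Cl2–H2O, −20 °C). In this variant the amine catalyst, which by the usual shielding model exposes the Si face of C-6, decides the configuration at C-6, and the softer iminium electrophile favours the γ-carbon. Hydrolytic turnover gives 20.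

Step 3. The cycloaddition may fail through insufficient enantioface discrimination or through loss of regiocontrol, because the first bond must form at a fully substituted carbon. The fallback sets out from 2 and 4 and returns at 5. The cycloaddition is run with Me2AlCl (CH2Cl2, −78 °C), which should give racemic methyl (1SR,6SR)-3-[(tert-butyldimethylsilyl)oxy]-6-formyl-1-methylcyclohex-3-ene-1-carboxylate F3 with the same trans relationship. Condensation with (1R,2R)-N,N′-dimethyl-1,2-diphenylethane-1,2-diamine (4 Å molecular sieves, Et2O) gives two diastereomeric aminals. The (1S,6S)-configured one, methyl (1S,6S)-3-[(tert-butyldimethylsilyl)oxy]-6-[(4R,5R)-1,3-dimethyl-4,5-diphenylimidazolidin-2-yl]-1-methylcyclohex-3-ene-1-carboxylate F4, is separated by chromatography or crystallisation and cleaved on wet silica gel to give 5.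

Step 12. The decarbonylation may stall at the hindered aldehyde, or the alkylrhodium intermediate may undergo β-hydride elimination. The fallback sets out from 20 and returns at 21. NaBH(OAc)3 (CH2Cl2, 0 °C) should reduce only the aldehyde to methyl (1S,5S,6S,8aS)-5-{(3R)-5-[(tert-butyldiphenylsilyl)oxy]-3-methylpentyl}-6-(2-hydroxyethyl)-1,5-dimethyl-3-oxo-1,2,3,5,6,7,8,8a-octahydronaphthalene-1-carboxylate F5. I2, PPh3 and imidazole convert it into the iodide, methyl (1S,5S,6S,8aS)-5-{(3R)-5-[(tert-butyldiphenylsilyl)oxy]-3-methylpentyl}-6-(2-iodoethyl)-1,5-dimethyl-3-oxo-1,2,3,5,6,7,8,8a-octahydronaphthalene-1-carboxylate F6. Radical reduction with Bu3SnH and catalytic AIBN (benzene, 80 °C) then gives 21.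

**Further compounds**

F1 | step 11 | methyl (1S,2S,3E)-5-[(tert-butyldimethylsilyl)oxy]-3-{(5R)-7-[(tert-butyldiphenylsilyl)oxy]-5-methylheptan-2-ylidene}-2-[(3E)-5,5-diethoxypent-3-en-1-yl]-1-methylcyclohex-4-ene-1-carboxylate | COC(=O)[C@@]1(C)CC(O[Si](C)(C)C(C)(C)C)=C/C(=C(\C)CC[C@@H](C)CCO[Si](c2ccccc2)(c2ccccc2)C(C)(C)C)[C@@H]1CC/C=C/C(OCC)OCC
F2 | step 11 | methyl (1S,2S,3E)-5-[(tert-butyldimethylsilyl)oxy]-3-{(5R)-7-[(tert-butyldiphenylsilyl)oxy]-5-methylheptan-2-ylidene}-1-methyl-2-[(3E)-5-oxopent-3-en-1-yl]cyclohex-4-ene-1-carboxylate | COC(=O)[C@@]1(C)CC(O[Si](C)(C)C(C)(C)C)=C/C(=C(\C)CC[C@@H](C)CCO[Si](c2ccccc2)(c2ccccc2)C(C)(C)C)[C@@H]1CC/C=C/C=O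
F3 | step 3 | racemic methyl (1SR,6SR)-3-[(tert-butyldimethylsilyl)oxy]-6-formyl-1-methylcyclohex-3-ene-1-carboxylate | COC(=O)[C@@]1(C)CC(O[Si](C)(C)C(C)(C)C)=CC[C@@H]1C=O.COC(=O)[C@]1(C)CC(O[Si](C)(C)C(C)(C)C)=CC[C@H]1C=O
F4 | step 3 | methyl (1S,6S)-3-[(tert-butyldimethylsilyl)oxy]-6-[(4R,5R)-1,3-dimethyl-4,5-diphenylimidazolidin-2-yl]-1-methylcyclohex-3-ene-1-carboxylate | COC(=O)[C@@]1(C)CC(O[Si](C)(C)C(C)(C)C)=CC[C@@H]1C2N(C)[C@H](c3ccccc3)[C@@H](c3ccccc3)N2C
F5 | step 12 | methyl (1S,5S,6S,8aS)-5-{(3R)-5-[(tert-butyldiphenylsilyl)oxy]-3-methylpentyl}-6-(2-hydroxyethyl)-1,5-dimethyl-3-oxo-1,2,3,5,6,7,8,8a-octahydronaphthalene-1-carboxylate | COC(=O)[C@@]1(C)CC(=O)C=C2[C@@H]1CC[C@@H](CCO)[C@]2(C)CC[C@@H](C)CCO[Si](c1ccccc1)(c1ccccc1)C(C)(C)C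
F6 | step 12 | methyl (1S,5S,6S,8aS)-5-{(3R)-5-[(tert-butyldiphenylsilyl)oxy]-3-methylpentyl}-6-(2-iodoethyl)-1,5-dimethyl-3-oxo-1,2,3,5,6,7,8,8a-octahydronaphthalene-1-carboxylate | COC(=O)[C@@]1(C)CC(=O)C=C2[C@@H]1CC[C@@H](CCI)[C@]2(C)CC[C@@H](C)CCO[Si](c1ccccc1)(c1ccccc1)C(C)(C)C
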